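The target is traced back to its ring-B methyl ether. Each outer phenol ring comes from a 6-arylcyclohex-3-enone (silyl dienol ether, then DDQ), and each ketone from a nitro group by a Nef reaction.
Key disconnection: in rings A and C the bonds C1'–C6' and C2'–C3' are cut at the cyclohexene stage. This is a twofold Diels–Alder reaction of 2-allyl-4,6-bis[(E)-2-nitrovinyl]anisole (ring B) with two molecules of 2-allylbuta-1,3-diene.
Feature used: in rings A and C the oxygen-bearing C2' is ortho to the biaryl carbon C1' and 1,4 (para) to the allyl-bearing C5'. A 2-substituted butadiene leaves this pattern when it adds in the "para" sense to an aryl nitroalkene whose nitro carbon later becomes C–OH.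
The dienophile comes from 4-hydroxyisophthalaldehyde (O-allylation, Claisen rearrangement, O-methylation, double Henry condensation). The diene comes from chloroprene and allyl bromide through the dienyl Grignard reagent.
Ring order: ring B is bought; rings A and C are closed together as cyclohexenes in the key step and aromatized together three steps later.

Key step: step 6

Assumption: macranthol is achiral, so the stereocentres of the partly saturated intermediates are carried as racemic diastereomer mixtures and erased on aromatization. Outer-ring atoms are numbered C1' (bonded to ring B), C2' (nitro, later oxygen carbon) round to C6', with C5' bearing the allyl group.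

Step 1
Reactants: 1 4-hydroxyisophthalaldehyde; 2 allyl bromide
Product: 3 4-(allyloxy)isophthalaldehyde
Conditions: K2CO3, DMF, rt → 50 °C
Reagents that add atoms: none
Why: Williamson ether synthesis, in which the phenol acidified by its ortho- and para-formyl groups is deprotonated and O-alkylated by SN2 displacement on allyl bromide; no stereocentre is formed.

Step 2
Reactants: 3 4-(allyloxy)isophthalaldehyde
Product: 4 5-allyl-4-hydroxyisophthalaldehyde
Conditions: PhNEt2, 190 °C
Reagents that add atoms: none
Why: Aromatic Claisen rearrangement, whose [3,3] shift delivers the allyl group to C5, the only ortho carbon that carries hydrogen, after which tautomerization restores the phenol; no stereocentre is formed.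

Step 3
Reactants: 4 5-allyl-4-hydroxyisophthalaldehyde
Product: 5 5-allyl-4-methoxyisophthalaldehyde
Conditions: MeI, K2CO3, DMF, rt
Reagents that add atoms: iodomethane, CI
Why: Williamson O-methylation of the phenoxide gives a methyl ether that should survive the heat, base, reductant and oxidant of steps 4 to 10.

Step 4
Reactants: 5 5-allyl-4-methoxyisophthalaldehyde; 6 nitromethane (two molecules, used in excess)
Product: 7 2-allyl-4,6-bis[(E)-2-nitrovinyl]anisole
Conditions: 6 (10 equiv), NH4OAc, AcOH, 100 °C
Reagents that add atoms: none
Why: Twofold Henry (nitroaldol) condensation, one molecule of nitromethane per formyl group, through the iminium ions formed with NH4OAc, with dehydration under thermodynamic control to the E-nitroalkenes; the allyl group and the ether are inert.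

Step 5
Reactants: 8 chloroprene; 2 allyl bromide
Product: 10 2-allylbuta-1,3-diene (3-methylidenehexa-1,5-diene), via buta-1,3-dien-2-ylmagnesium chloride 9 (not isolated)
Conditions: Mg, ZnCl2 (cat.), THF, reflux; then 2, Li2CuCl4 (cat.), 0 °C → rt; fractional distillation
Reagents that add atoms: none
Why: Grignard formation at the vinylic C–Cl bond followed by copper-catalysed coupling of the dienyl Grignard reagent at its metal-bearing carbon with the allylic bromide should give the 2-substituted diene in preference to the allenic isomer; no stereocentre is formed.

Step 6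
Reactants: 7 2-allyl-4,6-bis[(E)-2-nitrovinyl]anisole; 10 2-allylbuta-1,3-diene (two molecules, used in excess)
Product: 11 2-allyl-4,6-bis[trans-6-nitro-3-(prop-2-enyl)cyclohex-3-en-1-yl]anisole
Conditions: 10 (6 equiv), BHT (cat.), PhMe, sealed tube, 125 °C
Reagents that add atoms: none
Why: Each outer ring should close by a concerted but asynchronous normal-demand [4+2] cycloaddition between the HOMO of the s-cis diene and the LUMO of the nitroalkene, the closest known reaction type being the thermal Diels–Alder reaction of β-nitrostyrenes with isoprene or 2,3-dimethylbutadiene. Both cyclohexenes close by intermolecular cycloaddition, C1'–C6' and C2'–C3' forming in the same step, and the two nitrovinyl arms react one after the other. Suprafacial addition to the E-alkene sets aryl and nitro trans at C1'/C2' of each ring; the relative configuration between the two remote rings and the absolute configuration are not controlled, and all four centres are erased in steps 7 to 9. The step needs the "para" orientation twice: the nitro group puts the largest LUMO coefficient on the aryl-bearing β-carbon and the 2-allyl group puts the largest HOMO coefficient on the adjacent diene terminus, so this terminus should bond to C1' and the allyl carbon should end up 1,4 to the nitro carbon; because an alkyl group directs only moderately, the "meta" isomers are the expected by-products. The step also needs chemoselectivity for the conjugated nitroalkenes over the unactivated allyl alkenes, which the LUMO-lowering nitro group secures, while BHT suppresses radical polymerization.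

Step 7
Reactants: 11 2-allyl-4,6-bis[trans-6-nitro-3-(prop-2-enyl)cyclohex-3-en-1-yl]anisole
Product: 13 2-allyl-4,6-bis[6-oxo-3-(prop-2-enyl)cyclohex-3-en-1-yl]anisole, via disodium bis(nitronate) 12 (not isolated)
Conditions: NaOMe, MeOH, 0 °C; then aq. TiCl3, NH4OAc, MeOH/H2O, 0 °C → rt
Reagents that add atoms: water, O
Why: Reductive Nef reaction, in which each nitronate is reduced by trivalent titanium through the oxime to the N–H imine and hydrolysed at buffered pH to the ketone, conditions that leave alkenes and the aryl ether alone; the nitro-bearing stereocentres disappear and C1' becomes epimerizable, which is of no consequence.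

Step 8
Reactants: 13 2-allyl-4,6-bis[6-oxo-3-(prop-2-enyl)cyclohex-3-en-1-yl]anisole
Product: 14 2-allyl-4,6-bis[2-(tert-butyldimethylsilyloxy)-5-(prop-2-enyl)cyclohexa-2,4-dien-1-yl]anisole
Conditions: TBSOTf, Et3N, CH2Cl2, 0 °C
Reagents that add atoms: tert-butyldimethylsilyl trifluoromethanesulfonate, CC(C)(C)[Si](C)(C)OS(=O)(=O)C(F)(F)F
Why: Soft enolization and O-silylation of each β,γ-unsaturated ketone toward the doubly activated C3' should give the conjugated silyloxydiene, and any other enol ether regioisomer (or one formed from a conjugated enone isomer of 13) is also a cyclohexadiene that serves equally in step 9.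

Step 9
Reactants: 14 2-allyl-4,6-bis[2-(tert-butyldimethylsilyloxy)-5-(prop-2-enyl)cyclohexa-2,4-dien-1-yl]anisole
Product: 15 2-allyl-4,6-bis[5-allyl-2-(tert-butyldimethylsilyloxy)phenyl]anisole
Conditions: DDQ, 2,6-lutidine, PhMe, 0 °C → rt
Reagents that add atoms: none
Why: Dehydrogenative aromatization of a cyclohexadiene: DDQ abstracts hydride from ring C6' to give an oxygen-stabilized cyclohexadienyl cation that loses the C1' proton. The silyl group keeps each new 4-allylphenol masked from quinone oxidation. This route is preferred to α-selenoxide elimination (the kinetic α-carbon C3' has only a vinylic β-hydrogen) and to pentavalent iodine oxidants (they attack free phenols). The last stereocentres vanish here.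

Step 10
Reactants: 15 2-allyl-4,6-bis[5-allyl-2-(tert-butyldimethylsilyloxy)phenyl]anisole
Product: 16 2-allyl-4,6-bis(5-allyl-2-hydroxyphenyl)anisole
Conditions: TBAF, THF, 0 °C; aq. NH4Cl
Reagents that add atoms: none
Why: Fluoride-induced cleavage of the aryl silyl ethers, driven by the Si–F bond, leaves the methyl ether and the three allyl groups untouched.

Step 11
Reactants: 16 2-allyl-4,6-bis(5-allyl-2-hydroxyphenyl)anisole
Product: 18 macranthol, via tris(dibromoboryl) ether 17 (not isolated)
Conditions: BBr3, CH2Cl2, −78 → 0 °C; then H2O
Reagents that add atoms: none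
Why: Lewis-acid demethylation, in which BBr3 coordinates the hindered ether oxygen and bromide removes the methyl group by SN2, the low temperature sparing the allyl groups, and hydrolysis of the aryl borates releases the triphenol.

Compound list
1 | 4-hydroxyisophthalaldehyde | O=Cc1ccc(O)c(C=O)c1 | starting material
2 | allyl bromide | C=CCBr | starting material
3 | 4-(allyloxy)isophthalaldehyde | C=CCOc1ccc(C=O)cc1C=O | intermediate
4 | 5-allyl-4-hydroxyisophthalaldehyde | C=CCc1cc(C=O)cc(C=O)c1O | intermediate
5 | 5-allyl-4-methoxyisophthalaldehyde | C=CCc1cc(C=O)cc(C=O)c1OC | intermediate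
6 | nitromethane | C[N+](=O)[O-] | starting material
7 | 2-allyl-4,6-bis[(E)-2-nitrovinyl]anisole | C=CCc1cc(/C=C/[N+](=O)[O-])cc(/C=C/[N+](=O)[O-])c1OC | intermediate
8 | chloroprene (2-chlorobuta-1,3-diene) | C=CC(Cl)=C | starting material
9 | buta-1,3-dien-2-ylmagnesium chloride (not isolated) | C=CC(=C)[Mg]Cl | intermediate
10 | 2-allylbuta-1,3-diene (3-methylidenehexa-1,5-diene) | C=CCC(=C)C=C | intermediate
11 | 2-allyl-4,6-bis[trans-6-nitro-3-(prop-2-enyl)cyclohex-3-en-1-yl]anisole (racemic; aryl and nitro trans in each ring, (1R*,6S*); one of the two ring-to-ring diastereomers drawn, both expected) | C=CCc1cc([C@H]2CC(CC=C)=CC[C@@H]2[N+](=O)[O-])cc([C@H]2CC(CC=C)=CC[C@@H]2[N+](=O)[O-])c1OC | intermediate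
12 | disodium bis(nitronate) of 11 (not isolated; C1' centres unassigned) | C=CCc1cc(C2CC(CC=C)=CCC2=[N+]([O-])[O-])cc(C2CC(CC=C)=CCC2=[N+]([O-])[O-])c1OC.[Na+].[Na+] | intermediate
13 | 2-allyl-4,6-bis[6-oxo-3-(prop-2-enyl)cyclohex-3-en-1-yl]anisole (mixture of racemic diastereomers, epimerizable C1' centres unassigned) | C=CCc1cc(C2CC(CC=C)=CCC2=O)cc(C2CC(CC=C)=CCC2=O)c1OC | intermediate
14 | 2-allyl-4,6-bis[2-(tert-butyldimethylsilyloxy)-5-(prop-2-enyl)cyclohexa-2,4-dien-1-yl]anisole (mixture of racemic diastereomers, C1' centres unassigned) | C=CCc1cc(C2CC(CC=C)=CC=C2O[Si](C)(C)C(C)(C)C)cc(C2CC(CC=C)=CC=C2O[Si](C)(C)C(C)(C)C)c1OC | intermediate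
15 | 2-allyl-4,6-bis[5-allyl-2-(tert-butyldimethylsilyloxy)phenyl]anisole (achiral) | C=CCc1ccc(O[Si](C)(C)C(C)(C)C)c(-c2cc(CC=C)c(OC)c(-c3cc(CC=C)ccc3O[Si](C)(C)C(C)(C)C)c2)c1 | intermediate
16 | 2-allyl-4,6-bis(5-allyl-2-hydroxyphenyl)anisole (achiral) | C=CCc1ccc(O)c(-c2cc(CC=C)c(OC)c(-c3cc(CC=C)ccc3O)c2)c1 | intermediate
17 | tris(O-dibromoboryl) derivative of macranthol (not isolated) | C=CCc1ccc(OB(Br)Br)c(-c2cc(CC=C)c(OB(Br)Br)c(-c3cc(CC=C)ccc3OB(Br)Br)c2)c1 | intermediate
18 | macranthol, 2-allyl-4,6-bis(5-allyl-2-hydroxyphenyl)phenol (achiral) | C=CCc1ccc(O)c(-c2cc(CC=C)c(O)c(-c3cc(CC=C)ccc3O)c2)c1 | target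

Total step count: 11.
Longest linear sequence: 10 steps (1 to 18 through steps 1–4 and 6–11); step 5 is a one-step side branch.

Steps most likely to fail

Step 6. One or both cycloadditions may take the "meta" orientation, because an alkyl substituent polarizes the diene only weakly. Slow reaction at the more hindered arm next to the methoxy group may also let diene dimerization and nitroalkene polymerization compete. The fallback sets out from 7 and replaces the diene by commercial 2-(trimethylsilyloxy)buta-1,3-diene (PhMe, 110 °C), whose oxygen substituent should enforce the "para" orientation far more strongly. It should give 2-allyl-4,6-bis[trans-6-nitro-3-(trimethylsilyloxy)cyclohex-3-en-1-yl]anisole F1. Each secondary nitro group is a stronger acid than the ketone whose enolate has to be trapped, so the nitro groups are deprotonated first (KN(SiMe3)2, THF, −78 °C), which also sets up the Nef reaction. The silyl enol ethers are then cleaved to the regiodefined potassium enolates and O-triflated (KOt-Bu, then PhNTf2, −78 → −20 °C), and the nitronate solution is added to buffered aqueous TiCl3 (NH4OAc) as in step 7. This should give 2-allyl-4,6-bis[6-oxo-3-(trifluoromethylsulfonyloxy)cyclohex-3-en-1-yl]anisole F2. A twofold Stille coupling with allyltributylstannane (Pd(PPh3)4, LiCl, THF, 65 °C) places the allyl groups on C5' under neutral conditions. The fallback comes back to the route at 13, so steps 6 and 7 are bypassed.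

Step 9. DDQ may abstract hydride from the doubly allylic side-chain methylene or from the benzylic allyl positions instead of ring C6', moving allyl double bonds into conjugation. The silyl group may also be lost before aromatization, exposing a free 4-allylphenol to quinone oxidation. The fallback sets out from 14 and replaces hydride abstraction by halogenation and elimination. Bromination of the silyl dienol ethers at the γ-carbon C5' (NBS, THF, −78 °C, far faster than addition to the isolated alkenes), the usual site of halogen attack on such dienol ethers, should give 2-allyl-4,6-bis[5-bromo-2-oxo-5-(prop-2-enyl)cyclohex-3-en-1-yl]anisole F3. Dehydrobromination toward C6' (Li2CO3, LiBr, DMF, 90 °C) and tautomerization of the resulting linearly conjugated dienones should then give the free bisphenol. The fallback comes back to the route at 16, so steps 9 and 10 are bypassed.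

Step 7. Reduction may stop at the oxime, or the ring double bond may migrate at the nitronate or ketone stage and the β,γ-unsaturated ketone may self-condense during the buffered work-up. The fallback sets out from 11 and makes the oxime on purpose under nearly neutral conditions. Reduction with SnCl2, PhSH and Et3N (MeCN, rt) should give 2-allyl-4,6-bis[6-(hydroxyimino)-3-(prop-2-enyl)cyclohex-3-en-1-yl]anisole F4. Transoximation to aqueous glyoxylic acid (THF/H2O, rt) then releases the ketones. The fallback comes back to the route at 13.

Further compounds
F1 | step 6 | 2-allyl-4,6-bis[trans-6-nitro-3-(trimethylsilyloxy)cyclohex-3-en-1-yl]anisole | C=CCc1cc([C@H]2CC(O[Si](C)(C)C)=CC[C@@H]2[N+](=O)[O-])cc([C@H]2CC(O[Si](C)(C)C)=CC[C@@H]2[N+](=O)[O-])c1OC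
F2 | step 6 | 2-allyl-4,6-bis[6-oxo-3-(trifluoromethylsulfonyloxy)cyclohex-3-en-1-yl]anisole | C=CCc1cc(C2CC(OS(=O)(=O)C(F)(F)F)=CCC2=O)cc(C2CC(OS(=O)(=O)C(F)(F)F)=CCC2=O)c1OC
F3 | step 9 | 2-allyl-4,6-bis[5-bromo-2-oxo-5-(prop-2-enyl)cyclohex-3-en-1-yl]anisole | C=CCc1cc(C2CC(Br)(CC=C)C=CC2=O)cc(C2CC(Br)(CC=C)C=CC2=O)c1OC
F4 | step 7 | 2-allyl-4,6-bis[6-(hydroxyimino)-3-(prop-2-enyl)cyclohex-3-en-1-yl]anisole | C=CCc1cc(C2CC(CC=C)=CCC2=NO)cc(C2CC(CC=C)=CCC2=NO)c1OC
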